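**Retrosynthetic overview**
- The acetate and the tertiary carbinol are installed last (acetylation; double MeLi addition to a dienoate); the cis epoxy alcohol comes from a 6-methylcyclohept-5-en-4-one by nucleophilic epoxidation, then hydride delivery anti to the oxirane.
- The dienyl side chain comes from a C1 acetyl group by Horner–Wadsworth–Emmons olefination with a 4-phosphonocrotonate.
- The enone of the seven-membered ring is built on the surviving ring ketone (dehydrogenation, methyl conjugate addition, Saegusa–Ito oxidation).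
- Key step: an enantioselective, desymmetrising copper-hydride reductive aldol cyclisation of a prochiral 2,2-disubstituted cycloheptane-1,3-dione sets the quaternary centre and closes the five-membered ring; the trans ring fusion follows by dissolving-metal reduction.
- Ring order: the seven-membered ring is bought (cycloheptane-1,3-dione), the five-membered ring is formed in the key step, the oxirane last.

Assumption: the ligand in step 4 is defined as the enantiomer that gives the (3aS) series, and the two transient centres of the aldol intermediates are drawn syn-aldol and cis-fused by analogy.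

Names use azulene numbering: C3a carries the angular methyl, C4 the ring oxygen next to it, C5/C6 the oxirane, C8a the ring-fusion hydrogen, C1 the side chain.

**Step 1**
Reactants: 1 cycloheptane-1,3-dione
Product: 2 2-methylcycloheptane-1,3-dione
Conditions: MeI (1.05 equiv), K2CO3, acetone, 56 °C
Reagents that add atoms: iodomethane (CI)
Why: Enolate C-alkylation of the doubly activated methylene of a cyclic 1,3-dione; no stereocentre is formed.

**Step 2**
Reactants: 2 2-methylcycloheptane-1,3-dione; 3 allyl methyl carbonate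
Product: 4 2-methyl-2-(prop-2-en-1-yl)cycloheptane-1,3-dione
Conditions: Pd(PPh3)4 (2 mol%), THF, rt
Reagents that add atoms: none
Why: Tsuji–Trost allylation under neutral conditions; the carbonate ionises to a π-allylpalladium methoxide that deprotonates 2 and allylates carbon only, giving the prochiral quaternary carbon.

**Step 3**
Reactants: 4 2-methyl-2-(prop-2-en-1-yl)cycloheptane-1,3-dione; 5 but-3-en-2-one
Product: 6 2-methyl-2-[(2E)-4-oxopent-2-en-1-yl]cycloheptane-1,3-dione
Conditions: second-generation Grubbs catalyst (3 mol%), 5 (3 equiv), CH2Cl2, 40 °C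
Reagents that add atoms: none
Why: Olefin cross-metathesis of a terminal alkene with an electron-poor enone gives the E-enone selectively; the non-enolisable dione is inert.

**Step 4**
Reactants: 6 2-methyl-2-[(2E)-4-oxopent-2-en-1-yl]cycloheptane-1,3-dione
Product: 9 (3aS)-1-acetyl-3a-methyl-3,3a,5,6,7,8-hexahydroazulen-4(2H)-one, via silyl ether 7 (not isolated), via ketol 8 (not isolated)
Conditions: Cu(OAc)2 (5 mol%), DTBM-SEGPHOS (5.5 mol%, enantiomer giving the (3aS)-enone), (EtO)2MeSiH (1.5 equiv), toluene, −20 °C; then TsOH·H2O, toluene, 60 °C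
Reagents that add atoms: none
Why: Enantioselective desymmetrising reductive aldol cyclisation, in which ligated copper hydride adds 1,4 to the enone and the chiral copper enolate attacks one of the two enantiotopic ring carbonyls through a closed transition state, fixing the quaternary centre (3aS); acid then cleaves the silyl ether and dehydrates the tertiary β-hydroxy ketone (E1cB) to the conjugated enone, erasing the two transient centres.

**Step 5**
Reactants: 9 (3aS)-1-acetyl-3a-methyl-3,3a,5,6,7,8-hexahydroazulen-4(2H)-one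
Product: 11 (1R,3aS,8aS)-1-acetyl-3a-methyloctahydroazulen-4(1H)-one, via lithium enolate 10 (not isolated)
Conditions: Li (2.2 equiv), NH3(l)/THF, −78 °C; NH4Cl; then NaOMe (0.1 equiv), MeOH, 0 °C
Reagents that add atoms: none
Why: Dissolving-metal enone reduction, in which the β-carbanion at C8a is protonated on the face opposite the axial angular methyl to give the trans ring fusion (8aS), the saturated ring ketone survives without excess proton donor, and brief methoxide equilibration places the C1 acetyl trans to the C8a–C8 bond (1R).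

**Step 6**
Reactants: 11 (1R,3aS,8aS)-1-acetyl-3a-methyloctahydroazulen-4(1H)-one; 12 ethyl (2E)-4-(diethoxyphosphoryl)but-2-enoate
Product: 13 ethyl (2E,4E)-5-[(1R,3aS,8aS)-3a-methyl-4-oxodecahydroazulen-1-yl]hexa-2,4-dienoate
Conditions: LiN(SiMe3)2, THF, −78 °C to 40 °C
Reagents that add atoms: none
Why: Vinylogous Horner–Wadsworth–Emmons olefination; the phosphonate anion attacks only the methyl ketone (the ring ketone is neopentyl) and gives the (2E,4E)-dienoate as major isomer, the 4Z isomer being removed by chromatography.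

**Step 7**
Reactants: 13 ethyl (2E,4E)-5-[(1R,3aS,8aS)-3a-methyl-4-oxodecahydroazulen-1-yl]hexa-2,4-dienoate
Product: 14 ethyl (2E,4E)-5-[(1R,3aS,8aS)-3a-methyl-4-oxo-1,2,3,3a,4,7,8,8a-octahydroazulen-1-yl]hexa-2,4-dienoate
Conditions: IBX (1.5 equiv), DMSO/toluene, 70 °C
Reagents that add atoms: none
Why: IBX dehydrogenation through the enol; only C5 can enolise because C3a is quaternary, so a single cycloheptenone forms.

**Step 8**
Reactants: 14 ethyl (2E,4E)-5-[(1R,3aS,8aS)-3a-methyl-4-oxo-1,2,3,3a,4,7,8,8a-octahydroazulen-1-yl]hexa-2,4-dienoate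
Product: 16 ethyl (2E,4E)-5-[(1R,3aS,8aS)-3a,6-dimethyl-4-oxo-1,2,3,3a,4,7,8,8a-octahydroazulen-1-yl]hexa-2,4-dienoate, via silyl enol ether 15 (not isolated)
Conditions: MeMgBr (1.3 equiv), CuBr·SMe2 (10 mol%), Me3SiCl, THF, −78 °C; then Pd(OAc)2 (1.1 equiv), MeCN, rt
Reagents that add atoms: methylmagnesium bromide (C[Mg]Br)
Why: Copper-catalysed conjugate addition with silyl trapping (the ring enone is far more reactive than the δ,δ-disubstituted dienoate) followed by Saegusa–Ito oxidation returns the enone with the methyl on C6; the transient C6 centre is erased.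

**Step 9**
Reactants: 16 ethyl (2E,4E)-5-[(1R,3aS,8aS)-3a,6-dimethyl-4-oxo-1,2,3,3a,4,7,8,8a-octahydroazulen-1-yl]hexa-2,4-dienoate
Product: 17 ethyl (2E,4E)-5-[(1R,3aS,5R,6R,8aS)-5,6-epoxy-3a,6-dimethyl-4-oxodecahydroazulen-1-yl]hexa-2,4-dienoate
Conditions: t-BuOOH, DBU, CH2Cl2, 0 °C to rt
Reagents that add atoms: tert-butyl hydroperoxide (CC(C)(C)OO)
Why: Weitz–Scheffer nucleophilic epoxidation; the hydroperoxide adds and closes on the face opposite the axial angular methyl (which is 1,3-diaxial to C5), giving the 5R,6R oxirane, while the dienoate is too poor an acceptor to react.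

**Step 10**
Reactants: 17 ethyl (2E,4E)-5-[(1R,3aS,5R,6R,8aS)-5,6-epoxy-3a,6-dimethyl-4-oxodecahydroazulen-1-yl]hexa-2,4-dienoate
Product: 18 ethyl (2E,4E)-5-[(1R,3aS,4S,5S,6R,8aS)-5,6-epoxy-4-hydroxy-3a,6-dimethyldecahydroazulen-1-yl]hexa-2,4-dienoate
Conditions: NaBH4, CeCl3·7H2O, MeOH, −78 °C
Reagents that add atoms: none
Why: Luche 1,2-reduction; hydride is delivered anti to the oxirane C–O bond (Felkin–Anh with oxygen as the polar group, the usual course for cyclic α,β-epoxy ketones), giving the cis epoxy alcohol (4S) and leaving the ester untouched.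

**Step 11**
Reactants: 18 ethyl (2E,4E)-5-[(1R,3aS,4S,5S,6R,8aS)-5,6-epoxy-4-hydroxy-3a,6-dimethyldecahydroazulen-1-yl]hexa-2,4-dienoate
Product: 19 (1R,3aS,4S,5S,6R,8aS)-5,6-epoxy-1-[(2E,4E)-6-hydroxy-6-methylhepta-2,4-dien-2-yl]-3a,6-dimethyldecahydroazulen-4-ol
Conditions: MeLi (4 equiv), THF, −78 to −40 °C
Reagents that add atoms: methyllithium ([Li]C)
Why: Double 1,2-addition of methyllithium to the ester gives the tertiary alcohol; one equivalent is consumed by the hydroxyl, and the hindered trisubstituted oxirane (cis to the alkoxide, so no Payne shift) survives at low temperature.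

**Step 12**
Reactants: 19 (1R,3aS,4S,5S,6R,8aS)-5,6-epoxy-1-[(2E,4E)-6-hydroxy-6-methylhepta-2,4-dien-2-yl]-3a,6-dimethyldecahydroazulen-4-ol
Product: 20 (1R,3aS,4S,5S,6R,8aS)-5,6-epoxy-1-[(2E,4E)-6-hydroxy-6-methylhepta-2,4-dien-2-yl]-3a,6-dimethyldecahydroazulen-4-yl acetate
Conditions: Ac2O, pyridine, DMAP (cat.), CH2Cl2, 0 °C to rt
Reagents that add atoms: acetic anhydride (CC(=O)OC(C)=O)
Why: DMAP-catalysed acylation of the secondary alcohol; the tertiary allylic alcohol does not acylate under these conditions.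

**Compound list**
1 | cycloheptane-1,3-dione | O=C1CCCCC(=O)C1 | starting material
2 | 2-methylcycloheptane-1,3-dione | CC1C(=O)CCCCC1=O | intermediate
3 | allyl methyl carbonate | C=CCOC(=O)OC | starting material
4 | 2-methyl-2-(prop-2-en-1-yl)cycloheptane-1,3-dione | C=CCC1(C)C(=O)CCCCC1=O | intermediate
5 | but-3-en-2-one | CC(=O)C=C | starting material
6 | 2-methyl-2-[(2E)-4-oxopent-2-en-1-yl]cycloheptane-1,3-dione | CC(=O)/C=C/CC1(C)C(=O)CCCCC1=O | intermediate
7 | (1S,3aS,8aS)-1-acetyl-8a-[diethoxy(methyl)silyloxy]-3a-methyloctahydroazulen-4(1H)-one | O=C1CCCC[C@]2(O[Si](C)(OCC)OCC)[C@@H](C(C)=O)CC[C@]12C | intermediate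
8 | (1S,3aS,8aS)-1-acetyl-8a-hydroxy-3a-methyloctahydroazulen-4(1H)-one (methyl, hydroxyl, acetyl all cis) | O=C1CCCC[C@]2(O)[C@@H](C(C)=O)CC[C@]12C | intermediate
9 | (3aS)-1-acetyl-3a-methyl-3,3a,5,6,7,8-hexahydroazulen-4(2H)-one | O=C1CCCCC2=C(C(C)=O)CC[C@]12C | intermediate
10 | lithium (1Z)-1-[(3aS,8aS)-3a-methyl-4-oxooctahydroazulen-1(2H)-ylidene]ethan-1-olate | O=C1CCCC[C@H]2/C(=C(/C)[O-])CC[C@]12C.[Li+] | intermediate
11 | (1R,3aS,8aS)-1-acetyl-3a-methyloctahydroazulen-4(1H)-one (trans-fused; acetyl trans to the angular methyl) | O=C1CCCC[C@H]2[C@H](C(C)=O)CC[C@]12C | intermediate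
12 | ethyl (2E)-4-(diethoxyphosphoryl)but-2-enoate | CCOC(=O)/C=C/CP(=O)(OCC)OCC | starting material
13 | ethyl (2E,4E)-5-[(1R,3aS,8aS)-3a-methyl-4-oxodecahydroazulen-1-yl]hexa-2,4-dienoate | O=C1CCCC[C@H]2[C@H](/C(C)=C/C=C/C(=O)OCC)CC[C@]12C | intermediate
14 | ethyl (2E,4E)-5-[(1R,3aS,8aS)-3a-methyl-4-oxo-1,2,3,3a,4,7,8,8a-octahydroazulen-1-yl]hexa-2,4-dienoate | O=C1C=CCC[C@H]2[C@H](/C(C)=C/C=C/C(=O)OCC)CC[C@]12C | intermediate
15 | ethyl (2E,4E)-5-[(1R,3aS,8aS)-3a,6-dimethyl-4-(trimethylsilyloxy)-1,2,3,3a,6,7,8,8a-octahydroazulen-1-yl]hexa-2,4-dienoate (both C6 epimers) | C[Si](C)(C)OC1=CC(C)CC[C@H]2[C@H](/C(C)=C/C=C/C(=O)OCC)CC[C@]12C | intermediate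
16 | ethyl (2E,4E)-5-[(1R,3aS,8aS)-3a,6-dimethyl-4-oxo-1,2,3,3a,4,7,8,8a-octahydroazulen-1-yl]hexa-2,4-dienoate | O=C1C=C(C)CC[C@H]2[C@H](/C(C)=C/C=C/C(=O)OCC)CC[C@]12C | intermediate
17 | ethyl (2E,4E)-5-[(1R,3aS,5R,6R,8aS)-5,6-epoxy-3a,6-dimethyl-4-oxodecahydroazulen-1-yl]hexa-2,4-dienoate | O=C1[C@@H]2O[C@]2(C)CC[C@H]2[C@H](/C(C)=C/C=C/C(=O)OCC)CC[C@]12C | intermediate
18 | ethyl (2E,4E)-5-[(1R,3aS,4S,5S,6R,8aS)-5,6-epoxy-4-hydroxy-3a,6-dimethyldecahydroazulen-1-yl]hexa-2,4-dienoate | O[C@@H]1[C@@H]2O[C@]2(C)CC[C@H]2[C@H](/C(C)=C/C=C/C(=O)OCC)CC[C@]12C | intermediate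
19 | (1R,3aS,4S,5S,6R,8aS)-5,6-epoxy-1-[(2E,4E)-6-hydroxy-6-methylhepta-2,4-dien-2-yl]-3a,6-dimethyldecahydroazulen-4-ol | O[C@@H]1[C@@H]2O[C@]2(C)CC[C@H]2[C@H](/C(C)=C/C=C/C(C)(C)O)CC[C@]12C | intermediate
20 | (1R,3aS,4S,5S,6R,8aS)-5,6-epoxy-1-[(2E,4E)-6-hydroxy-6-methylhepta-2,4-dien-2-yl]-3a,6-dimethyldecahydroazulen-4-yl acetate (CNP0265175.2) | CC(=O)O[C@@H]1[C@@H]2O[C@]2(C)CC[C@H]2[C@H](/C(C)=C/C=C/C(C)(C)O)CC[C@]12C | target

**Totals**
Total step count: 12. Longest linear sequence: 12 steps (1 to 20).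

**Three steps most likely to fail**

Step 4 (key step). The copper-hydride desymmetrisation is precedented for five- and six-membered 1,3-diones, but a seven-membered dione may give lower enantioselectivity or competing 1,2-reduction, and the sense of induction is not assigned in advance. Fallback, setting out from 6: hydrogenate the side-chain alkene (H2, Pd/C, EtOAc) to 2-methyl-2-(4-oxopentyl)cycloheptane-1,3-dione F1. Then replace the metal hydride by Brønsted-acid organocatalysis: a chiral phosphoric acid (the TRIP enantiomer that delivers the (3aS) product, toluene, 80 °C) promotes a desymmetrising intramolecular aldol condensation through the internal enol of the methyl ketone. Five-ring closure is favoured over seven, and the product is 9, where the route is rejoined.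

Step 5. Two things can go wrong: protonation at C8a may give the cis ring fusion, and the ring ketone may be over-reduced. In addition, 11 is a 1,5-diketone, so base exposure must be kept short. Fallback, setting out from 8 (isolated by stopping step 4 before the acid stage): acylate the tertiary hydroxyl with methyl chlorooxoacetate (DMAP, pyridine, CH2Cl2) to give methyl (1S,3aS,8aS)-1-acetyl-3a-methyl-4-oxooctahydroazulen-8a(1H)-yl oxalate F2. Radical deoxygenation (Bu3SnH, AIBN, toluene, 110 °C) generates the tertiary C8a radical, which takes hydrogen on the face opposite the two cis neighbours (angular methyl and acetyl). This gives the trans-fused (1S,3aS,8aS)-1-acetyl-3a-methyloctahydroazulen-4(1H)-one F3 without ever forming the enone or touching the ring ketone. NaOMe in MeOH then epimerises C1, and the route is rejoined at 11.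

Step 10. The oxirane directs hydride to the face that also carries the axial angular methyl, so the two controlling elements oppose each other and the C4 epimer may dominate. Fallback, setting out from 17, moves the oxygen instead of delivering hydride. Wharton transposition (N2H4·H2O, AcOH cat., MeOH, 0 °C to rt) passes through ethyl (2E,4E)-5-[(1R,3aS,5S,6R,8aS)-5,6-epoxy-4-hydrazinylidene-3a,6-dimethyldecahydroazulen-1-yl]hexa-2,4-dienoate F4 (not isolated). This loses nitrogen to give the tertiary allylic alcohol ethyl (2E,4E)-5-[(1R,3aR,6R,8aS)-6-hydroxy-3a,6-dimethyl-1,2,3,3a,6,7,8,8a-octahydroazulen-1-yl]hexa-2,4-dienoate F5, with the C6 oxygen still on the face opposite the angular methyl. A suprafacial 1,3-hydroxyl shift (Re2O7 cat., Et2O, 0 °C) carries that oxygen to C4 on the same face, giving ethyl (2E,4E)-5-[(1R,3aS,4R,8aS)-4-hydroxy-3a,6-dimethyl-1,2,3,3a,4,7,8,8a-octahydroazulen-1-yl]hexa-2,4-dienoate F6. Hydroxyl-directed syn epoxidation (VO(acac)2, t-BuOOH, CH2Cl2) then gives 18, where the route is rejoined.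

**Further compounds**
F1 | step 4 | 2-methyl-2-(4-oxopentyl)cycloheptane-1,3-dione | CC(=O)CCCC1(C)C(=O)CCCCC1=O
F2 | step 5 | methyl (1S,3aS,8aS)-1-acetyl-3a-methyl-4-oxooctahydroazulen-8a(1H)-yl oxalate | O=C1CCCC[C@]2(OC(=O)C(=O)OC)[C@@H](C(C)=O)CC[C@]12C
F3 | step 5 | (1S,3aS,8aS)-1-acetyl-3a-methyloctahydroazulen-4(1H)-one | O=C1CCCC[C@H]2[C@@H](C(C)=O)CC[C@]12C
F4 | step 10 | ethyl (2E,4E)-5-[(1R,3aS,5S,6R,8aS)-5,6-epoxy-4-hydrazinylidene-3a,6-dimethyldecahydroazulen-1-yl]hexa-2,4-dienoate | NN=C1[C@@H]2O[C@]2(C)CC[C@H]2[C@H](/C(C)=C/C=C/C(=O)OCC)CC[C@]12C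
F5 | step 10 | ethyl (2E,4E)-5-[(1R,3aR,6R,8aS)-6-hydroxy-3a,6-dimethyl-1,2,3,3a,6,7,8,8a-octahydroazulen-1-yl]hexa-2,4-dienoate | C1=C[C@](C)(O)CC[C@H]2[C@H](/C(C)=C/C=C/C(=O)OCC)CC[C@]12C
F6 | step 10 | ethyl (2E,4E)-5-[(1R,3aS,4R,8aS)-4-hydroxy-3a,6-dimethyl-1,2,3,3a,4,7,8,8a-octahydroazulen-1-yl]hexa-2,4-dienoate | O[C@@H]1C=C(C)CC[C@H]2[C@H](/C(C)=C/C=C/C(=O)OCC)CC[C@]12C
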